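Robustol: total synthesis through a macrocyclic vinylogous ester closure and late aromatisation of ring A

Cuts: once the two ring B O-CH3 bonds (protection only) and the aromaticity of ring A are taken back, the strategic cut is the bond between the diaryl ether oxygen on C1' of ring B and C3 of ring A, which opens the 22-membered ring. Further cuts are C4'-CH2 (aryl bromide + alkylzinc) and ring A into a C15 aldehyde (C5 plus the fourteen CH2), an acetonylidene ylide (C2 to C4) and diethyl malonate (C1, C6).
Enabling feature: on ring A the OH (C1), the O-aryl group (C3) and the chain (C5) are mutually meta, the pattern of the O-aryl enol ether of a symmetric 5-alkylcyclohexane-1,3-dione. On ring B the ether oxygen stands on C1' between the oxygen-bearing C2' and C6' with the chain on C4', so the phenoxide has no free ortho or para carbon and can bond only through oxygen.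
Forward order: ring B is bought aromatic and joined to the chain by Negishi coupling, and ring A is annulated at the other chain end as a cyclohexane-1,3-dione (Wittig, Michael-Claisen). The unmasked ring B phenoxide attacks the derived 3-chloroenone, forming the ether bond and the macrocycle in one event; ring A is then dehydrogenated to the phenol and the methyl ethers are cleaved.
Stereochemistry: robustol has no stereocentre. C5 of the chloroenone and of the macrocyclic enone is carried as a racemate and becomes sp2 on aromatisation, and the E-alkene of the enone disappears in the annulation.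

Key step: step 11

Remark on the chemistry: the 1,3-diones 15, 16 and 18, keto ester 13 and keto acid 14 are drawn in the diketo form although they are largely enolised; this has no bearing on the route.

Step 1
Reactants: 1 ω-pentadecalactone (oxacyclohexadecan-2-one)
Product: 2 15-bromopentadecanoic acid
Conditions: 33% HBr in AcOH, H2SO4 (cat.), 80 °C
Reagents that add atoms: hydrogen bromide, Br
Why: Acid-promoted opening of the macrolactone by bromide (SN2 at the O-CH2 carbon of the protonated ester) is the standard entry to ω-bromo acids, and no other functional group is present.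

Step 2
Reactants: 2 15-bromopentadecanoic acid
Product: 3 methyl 15-bromopentadecanoate
Conditions: MeOH, H2SO4 (cat.), reflux
Reagents that add atoms: methanol, CO
Why: Fischer esterification, under which the primary alkyl bromide is inert.

Step 3
Reactants: 4 4-bromo-2,6-dimethoxyphenol
Product: 5 2-(benzyloxy)-5-bromo-1,3-dimethoxybenzene
Conditions: BnBr, K2CO3, DMF, 25 to 60 °C
Reagents that add atoms: benzyl bromide, BrCc1ccccc1
Why: Williamson ether synthesis with a reactive benzylic halide, chosen because the benzyl ether survives the organozinc, hydride, ethoxide, hydroxide and hot acid of steps 4 to 7 and leaves by hydrogenolysis.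

Step 4
Reactants: 3 methyl 15-bromopentadecanoate; 5 2-(benzyloxy)-5-bromo-1,3-dimethoxybenzene
Product: 7 methyl 15-[4-(benzyloxy)-3,5-dimethoxyphenyl]pentadecanoate, via alkylzinc bromide 6 (not isolated)
Conditions: 3 (1.3 equiv), Zn dust, I2 (5 mol%), DMA, 80 °C; then 5, Pd(OAc)2 (2 mol%), SPhos (4 mol%), THF, 25 to 50 °C
Reagents that add atoms: zinc, [Zn] (stays only in intermediate 6)
Why: Iodine-activated zinc inserts into the primary C-Br bond without touching the ester, and in the Negishi sp3-sp2 coupling zerovalent palladium bearing a bulky electron-rich biaryl phosphine inserts readily into the electron-rich aryl bromide and reductively eliminates faster than β-hydride elimination.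

Step 5
Reactants: 7 methyl 15-[4-(benzyloxy)-3,5-dimethoxyphenyl]pentadecanoate
Product: 9 15-[4-(benzyloxy)-3,5-dimethoxyphenyl]pentadecanal, via aluminium hemiacetal 8 (not isolated)
Conditions: i-Bu2AlH (1.1 equiv), CH2Cl2, -78 °C; MeOH, then aq. potassium sodium tartrate
Reagents that add atoms: diisobutylaluminium hydride, CC(C)C[AlH]CC(C)C (aluminium and isobutyl groups stay only in intermediate 8)
Why: Partial reduction of an ester with one equivalent of hydride, in which the tetrahedral aluminium hemiacetal 8 (racemic, transient) is stable at -78 °C and releases the aldehyde only on hydrolysis, when no hydride is left.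

Step 6
Reactants: 9 15-[4-(benzyloxy)-3,5-dimethoxyphenyl]pentadecanal; 10 1-(triphenylphosphoranylidene)propan-2-one
Product: 11 (E)-18-[4-(benzyloxy)-3,5-dimethoxyphenyl]octadec-3-en-2-one
Conditions: 10 (1.3 equiv), toluene, 80 °C
Reagents that add atoms: none
Why: Wittig olefination with a stabilised ylide, which gives the E-enone selectively and tolerates every group in 9.

Step 7
Reactants: 11 (E)-18-[4-(benzyloxy)-3,5-dimethoxyphenyl]octadec-3-en-2-one; 12 diethyl malonate
Product: 15 5-{14-[4-(benzyloxy)-3,5-dimethoxyphenyl]tetradecyl}cyclohexane-1,3-dione, via keto ester 13 (not isolated), via keto acid 14 (not isolated)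
Conditions: 12 (1.2 equiv), NaOEt (1.2 equiv), EtOH, reflux; then aq. NaOH, reflux; then aq. HCl to pH 1, reflux
Reagents that add atoms: sodium hydroxide, [Na+].[OH-] (its oxygen stays only in intermediate 14 and leaves with the CO2)
Why: Michael addition of the malonate anion to C4 of the enone, Claisen (Dieckmann-type) closure of the methyl ketone enolate onto one ester, saponification and decarboxylation of the β-keto acid make up the classical dimedone-type annulation, and the stereocentres of 13 and 14 are of no account because 15 is achiral.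

Step 8
Reactants: 15 5-{14-[4-(benzyloxy)-3,5-dimethoxyphenyl]tetradecyl}cyclohexane-1,3-dione
Product: 16 5-[14-(4-hydroxy-3,5-dimethoxyphenyl)tetradecyl]cyclohexane-1,3-dione
Conditions: H2 (1 atm), 10% Pd/C, EtOAc-EtOH, 25 °C
Reagents that add atoms: none
Why: Catalytic hydrogenolysis of an aryl benzyl ether, under which the enolised dione, the arene and the methyl ethers are not reduced at 1 atm.

Step 9
Reactants: 16 5-[14-(4-hydroxy-3,5-dimethoxyphenyl)tetradecyl]cyclohexane-1,3-dione
Product: 18 5-{14-[4-(tert-butyldimethylsilyloxy)-3,5-dimethoxyphenyl]tetradecyl}cyclohexane-1,3-dione, via bis-silyl ether 17 (not isolated)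
Conditions: TBSCl (2.5 equiv), imidazole (5 equiv), DMF, 25 °C; then 5% aq. citric acid, THF, 25 °C
Reagents that add atoms: tert-butyldimethylsilyl chloride, CC(C)(C)[Si](C)(C)Cl
Why: Imidazole-promoted silylation takes both acidic OH groups, and because the enol silyl ether of 17 is a vinylogous silyl ester it is hydrolysed by dilute aqueous acid far faster than the acid-robust, flanked aryl silyl ether.

Step 10
Reactants: 18 5-{14-[4-(tert-butyldimethylsilyloxy)-3,5-dimethoxyphenyl]tetradecyl}cyclohexane-1,3-dione
Product: 19 3-chloro-5-{14-[4-(tert-butyldimethylsilyloxy)-3,5-dimethoxyphenyl]tetradecyl}cyclohex-2-en-1-one (racemic)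
Conditions: (COCl)2 (1.5 equiv), CH2Cl2, 0 to 40 °C
Reagents that add atoms: oxalyl chloride, O=C(Cl)C(=O)Cl
Why: Standard conversion of a cyclic 1,3-dione into its 3-chloroenone (vinylogous acid chloride formation, driven by loss of CO and CO2), which gives one constitutional isomer because 18 is symmetric and makes C5 a stereocentre without any bias, hence a racemate.

Step 11
Reactants: 19 3-chloro-5-{14-[4-(tert-butyldimethylsilyloxy)-3,5-dimethoxyphenyl]tetradecyl}cyclohex-2-en-1-one
Product: 21 macrocyclic 3-aryloxycyclohex-2-enone (racemic; enone C3 bonded to the ring B oxygen, enone C5 linked through (CH2)14 to C4' of the 2',6'-dimethoxyphenyl ring), via caesium phenoxide 20 (not isolated)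
Conditions: 19 added by syringe pump (12 h) to CsF (5 equiv), dry degassed DMF, 60 °C, final ca. 1 mM, Ar
Reagents that add atoms: caesium fluoride, [Cs+].[F-] (caesium stays only in intermediate 20)
Why: Fluoride removes the silyl group of 19 and leaves caesium phenoxide 20, whose oxygen adds to C3 of the β-chloroenone to give an enolate that restores the C2=C3 double bond by expelling chloride (conjugate addition-elimination at a vinylogous acyl chloride). The closest known reaction type is the intermolecular substitution of 3-chlorocyclohex-2-enones by phenoxides, and the fluoride-triggered high-dilution format is borrowed from macrocyclic SNAr diaryl ether closures. The one ring closed is the 22-membered macrocycle, formed end to end in a formally 22-exo-trig attack of oxygen on a planar, unhindered sp2 carbon across a strain-free (CH2)14 tether. No stereocentre is created, and the existing C5 centre stays racemic until step 12 removes it. The step needs ring closure over oligomerisation, which slow addition to about 1 mM secures, and O- over C-attack at a single electrophilic site, which the substrate secures because both ortho carbons (OMe) and the para carbon (chain) of the phenoxide are substituted and chloride marks C3 as the only carbon able to undergo substitution. The two methoxy groups beside the oxygen, a real handicap for copper- or palladium-mediated arylation of this phenol, count for little in an attack on a trigonal carbon that carries only a small leaving group.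

Step 12
Reactants: 21 macrocyclic 3-aryloxycyclohex-2-enone
Product: 23 robustol dimethyl ether, via cross-conjugated dienone 22 (not isolated)
Conditions: Pd(OCOCF3)2 (5 mol%), 2-(dimethylamino)pyridine (10 mol%), TsOH (20 mol%), O2 (1 atm), DMSO, 80 °C
Reagents that add atoms: none
Why: Aerobic palladium-catalysed dehydrogenation of a cyclohexenone, in which a divalent palladium enolate at C6 loses H-C5 by β-hydride elimination to give dienone 22, this tautomerises to the phenol with loss of the C5 stereocentre, and O2 returns the palladium to the divalent state.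

Step 13
Reactants: 23 robustol dimethyl ether
Product: 24 robustol
Conditions: BBr3 (5 equiv), CH2Cl2, -78 to 25 °C; then H2O
Reagents that add atoms: none
Why: BBr3 cleavage of aryl methyl ethers, in which bromide attacks only the methyl carbons of the boron-complexed ethers, so the diaryl ether, which offers no sp3 carbon, stays intact.

Compound list
1 | ω-pentadecalactone (oxacyclohexadecan-2-one) | O=C1CCCCCCCCCCCCCCO1 | starting material
2 | 15-bromopentadecanoic acid | OC(=O)CCCCCCCCCCCCCCBr | intermediate
3 | methyl 15-bromopentadecanoate | COC(=O)CCCCCCCCCCCCCCBr | intermediate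
4 | 4-bromo-2,6-dimethoxyphenol | COc1cc(Br)cc(OC)c1O | starting material
5 | 2-(benzyloxy)-5-bromo-1,3-dimethoxybenzene | COc1cc(Br)cc(OC)c1OCc1ccccc1 | intermediate
6 | (15-methoxy-15-oxopentadecyl)zinc bromide (not isolated) | COC(=O)CCCCCCCCCCCCCC[Zn]Br | intermediate
7 | methyl 15-[4-(benzyloxy)-3,5-dimethoxyphenyl]pentadecanoate | COC(=O)CCCCCCCCCCCCCCc1cc(OC)c(OCc2ccccc2)c(OC)c1 | intermediate
8 | diisobutylaluminium hemiacetal of 7 (racemic, not isolated) | COC(O[Al](CC(C)C)CC(C)C)CCCCCCCCCCCCCCc1cc(OC)c(OCc2ccccc2)c(OC)c1 | intermediate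
9 | 15-[4-(benzyloxy)-3,5-dimethoxyphenyl]pentadecanal | O=CCCCCCCCCCCCCCCc1cc(OC)c(OCc2ccccc2)c(OC)c1 | intermediate
10 | 1-(triphenylphosphoranylidene)propan-2-one | CC(=O)C=P(c1ccccc1)(c1ccccc1)c1ccccc1 | starting material
11 | (E)-18-[4-(benzyloxy)-3,5-dimethoxyphenyl]octadec-3-en-2-one | CC(=O)/C=C/CCCCCCCCCCCCCCc1cc(OC)c(OCc2ccccc2)c(OC)c1 | intermediate
12 | diethyl malonate | CCOC(=O)CC(=O)OCC | starting material
13 | ethyl 2-{14-[4-(benzyloxy)-3,5-dimethoxyphenyl]tetradecyl}-4,6-dioxocyclohexane-1-carboxylate (stereoisomer mixture, not isolated) | CCOC(=O)C1C(=O)CC(=O)CC1CCCCCCCCCCCCCCc1cc(OC)c(OCc2ccccc2)c(OC)c1 | intermediate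
14 | 2-{14-[4-(benzyloxy)-3,5-dimethoxyphenyl]tetradecyl}-4,6-dioxocyclohexane-1-carboxylic acid (stereoisomer mixture, not isolated) | OC(=O)C1C(=O)CC(=O)CC1CCCCCCCCCCCCCCc1cc(OC)c(OCc2ccccc2)c(OC)c1 | intermediate
15 | 5-{14-[4-(benzyloxy)-3,5-dimethoxyphenyl]tetradecyl}cyclohexane-1,3-dione | O=C1CC(=O)CC(CCCCCCCCCCCCCCc2cc(OC)c(OCc3ccccc3)c(OC)c2)C1 | intermediate
16 | 5-[14-(4-hydroxy-3,5-dimethoxyphenyl)tetradecyl]cyclohexane-1,3-dione | O=C1CC(=O)CC(CCCCCCCCCCCCCCc2cc(OC)c(O)c(OC)c2)C1 | intermediate
17 | 3-(tert-butyldimethylsilyloxy)-5-{14-[4-(tert-butyldimethylsilyloxy)-3,5-dimethoxyphenyl]tetradecyl}cyclohex-2-en-1-one (racemic, not isolated) | O=C1C=C(O[Si](C)(C)C(C)(C)C)CC(CCCCCCCCCCCCCCc2cc(OC)c(O[Si](C)(C)C(C)(C)C)c(OC)c2)C1 | intermediate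
18 | 5-{14-[4-(tert-butyldimethylsilyloxy)-3,5-dimethoxyphenyl]tetradecyl}cyclohexane-1,3-dione | O=C1CC(=O)CC(CCCCCCCCCCCCCCc2cc(OC)c(O[Si](C)(C)C(C)(C)C)c(OC)c2)C1 | intermediate
19 | 3-chloro-5-{14-[4-(tert-butyldimethylsilyloxy)-3,5-dimethoxyphenyl]tetradecyl}cyclohex-2-en-1-one (racemic) | O=C1C=C(Cl)CC(CCCCCCCCCCCCCCc2cc(OC)c(O[Si](C)(C)C(C)(C)C)c(OC)c2)C1 | intermediate
20 | caesium 4-[14-(3-chloro-5-oxocyclohex-3-en-1-yl)tetradecyl]-2,6-dimethoxyphenoxide (racemic, not isolated) | O=C1C=C(Cl)CC(CCCCCCCCCCCCCCc2cc(OC)c([O-])c(OC)c2)C1.[Cs+] | intermediate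
21 | macrocyclic 3-aryloxycyclohex-2-enone, 22-membered ring (racemic) | O=C1C=C2CC(C1)CCCCCCCCCCCCCCc1cc(OC)c(O2)c(OC)c1 | intermediate
22 | macrocyclic 3-aryloxy-5-alkylcyclohexa-2,5-dienone, keto tautomer of 23 (not isolated) | O=C1C=C2CC(=C1)CCCCCCCCCCCCCCc1cc(OC)c(O2)c(OC)c1 | intermediate
23 | robustol dimethyl ether | Oc1cc2cc(c1)Oc1c(OC)cc(cc1OC)CCCCCCCCCCCCCC2 | intermediate
24 | robustol | Oc1cc2cc(c1)Oc1c(O)cc(cc1O)CCCCCCCCCCCCCC2 | target

Total step count: 13.
Longest linear sequence: 12 steps (1 to 24 through steps 1, 2 and 4 to 13); step 3 is the only branch.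

Steps most likely to fail

Step 11. Intermolecular addition-elimination (oligomerisation) may outrun ring closure, or basic fluoride with traces of water may hydrolyse the chloroenone back to the dione. In the fallback the O-C3 bond is made intermolecularly and the 22-membered ring is closed inside the chain by ring-closing metathesis. It sets out from 4, 10 and 12 and returns at 21.
- Commercial undec-10-enal and 10 give (E)-tetradeca-3,13-dien-2-one F1.
- Compound 12 with NaOEt, then NaOH and HCl as in step 7, leads through the keto ester F2 and the keto acid F3 to 5-(dec-9-enyl)cyclohexane-1,3-dione F4.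
- Oxalyl chloride gives 3-chloro-5-(dec-9-enyl)cyclohex-2-enone F5, and 4 with K2CO3 in DMF gives the bromoaryl vinylogous ester F6.
- Hex-5-enylzinc bromide F7, made from commercial 6-bromohex-1-ene and zinc, is coupled with F6 under the conditions of step 4 to give the diene F8.
- The second-generation Grubbs catalyst in dilute CH2Cl2 closes the macrocyclic alkene F9 (E/Z mixture; 8 + 2 + 4 = 14 chain carbons).
- H2 over Pd/C saturates the disubstituted alkene, which is far more reactive than the push-pull enone, and gives 21.

Step 12. TsOH and the water formed in the oxidation may cleave the vinylogous aryl ester (ring opening) before dehydrogenation is complete, or the catalyst may be lost as palladium black. The fallback is a stoichiometric, non-acidic α'-selenenylation and selenoxide elimination. It sets out from 21 and returns at 23. Kinetic deprotonation at C6 with LiN(i-Pr)2 in THF at -78 °C followed by PhSeCl gives the 6-phenylselanyl enone F10. H2O2 in CH2Cl2-pyridine at 0 °C gives the selenoxide F11, whose syn elimination toward H-C5 gives dienone 22, and this tautomerises to 23.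

Step 9. Silylation of the flanked phenol may stay incomplete, or the aryl silyl group may be lost during the selective hydrolysis or under the HCl of step 10. The fallback uses no silyl group: the benzyl ether is kept until after chlorination and is removed without hydrogen. It sets out from 15 and returns at 21. Oxalyl chloride converts 15 into the benzyl-protected chloroenone F12. BCl3 with pentamethylbenzene as cation scavenger in CH2Cl2 at -78 °C removes the benzyl group and gives the free phenol chloroenone F13. Slow addition of F13 to Cs2CO3 in DMF at high dilution forms phenoxide 20 by deprotonation and closes the ring to 21.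

Further compounds
F1 | step 11 | (E)-tetradeca-3,13-dien-2-one | CC(=O)/C=C/CCCCCCCCC=C
F2 | step 11 | ethyl 2-(dec-9-enyl)-4,6-dioxocyclohexane-1-carboxylate (stereoisomer mixture) | CCOC(=O)C1C(=O)CC(=O)CC1CCCCCCCCC=C
F3 | step 11 | 2-(dec-9-enyl)-4,6-dioxocyclohexane-1-carboxylic acid (stereoisomer mixture) | OC(=O)C1C(=O)CC(=O)CC1CCCCCCCCC=C
F4 | step 11 | 5-(dec-9-enyl)cyclohexane-1,3-dione | O=C1CC(=O)CC(CCCCCCCCC=C)C1
F5 | step 11 | 3-chloro-5-(dec-9-enyl)cyclohex-2-en-1-one (racemic) | O=C1C=C(Cl)CC(CCCCCCCCC=C)C1
F6 | step 11 | 3-(4-bromo-2,6-dimethoxyphenoxy)-5-(dec-9-enyl)cyclohex-2-en-1-one (racemic) | O=C1C=C(Oc2c(OC)cc(Br)cc2OC)CC(CCCCCCCCC=C)C1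
F7 | step 11 | hex-5-enylzinc bromide | C=CCCCC[Zn]Br
F8 | step 11 | 5-(dec-9-enyl)-3-[4-(hex-5-enyl)-2,6-dimethoxyphenoxy]cyclohex-2-en-1-one (racemic) | O=C1C=C(Oc2c(OC)cc(CCCCC=C)cc2OC)CC(CCCCCCCCC=C)C1
F9 | step 11 | macrocyclic 3-aryloxycyclohex-2-enone with one chain alkene (racemic, E/Z mixture) | O=C1C=C2CC(C1)CCCCCCCCC=CCCCCc1cc(OC)c(O2)c(OC)c1
F10 | step 12 | 6-(phenylselanyl) derivative of 21 (racemic, diastereomer mixture) | O=C1C=C2CC(C1[Se]c3ccccc3)CCCCCCCCCCCCCCc3cc(OC)c(O2)c(OC)c3
F11 | step 12 | selenoxide of F10 (stereoisomer mixture) | O=C1C=C2CC(C1[Se](=O)c3ccccc3)CCCCCCCCCCCCCCc3cc(OC)c(O2)c(OC)c3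
F12 | step 9 | 3-chloro-5-{14-[4-(benzyloxy)-3,5-dimethoxyphenyl]tetradecyl}cyclohex-2-en-1-one (racemic) | O=C1C=C(Cl)CC(CCCCCCCCCCCCCCc2cc(OC)c(OCc3ccccc3)c(OC)c2)C1
F13 | step 9 | 3-chloro-5-[14-(4-hydroxy-3,5-dimethoxyphenyl)tetradecyl]cyclohex-2-en-1-one (racemic) | O=C1C=C(Cl)CC(CCCCCCCCCCCCCCc2cc(OC)c(O)c(OC)c2)C1
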